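## Retrosynthetic overview

1. Plicatic acid ⇒ remove three O-benzyl groups and open a γ-lactone (C2 carboxyl to C9 oxygen) ⇒ a tri-O-benzyl aryltetralin fused trans to a butyrolactone.
2. Cut the lactone C(=O)–O bond and the C1–C8a aryl bond of that tetracycle together ⇒ an open-chain benzylic carbinol, primary alcohol and methyl ester, held as a dioxolane.
3. ⇒ Hydride reduction of a bicyclic aldol γ-lactone. In it the C3 carboxyl is tied to the C1 oxygen, so the two tartrate carboxyls are differentiated.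
4. ⇒ Cut C1–C2 (aldol, aryl aldehyde) and C3–C4 (benzylation, benzylic bromide) back to dimethyl D-tartrate acetonide. It supplies C2, C3 and both tertiary carbinol oxygens and is the only source of chirality.
5. Ring order: a temporary γ-lactone forms in step 4 and is opened in step 5. In step 6 the butyrolactone closes first and carbocycle B second, in one acid operation. The butyrolactone is opened in step 7.

Assumption: target tetralin numbering is used throughout (C1 aryl-bearing, C2 carboxyl-bearing, C3 hydroxymethyl-bearing, C4 methylene, C9 the hydroxymethyl carbon; ring A is the fused arene, ring B the new carbocycle); LiN(i-Pr)2 is bought as a solution; the carbinol carbon made in step 4 (later C1) is carried as an epimer mixture, drawn without configuration, until step 6 sets it.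

## Route

Step 1
Reactants: 1 4-(benzyloxy)-3-methoxybenzyl alcohol
Product: 2 4-(benzyloxy)-3-methoxybenzyl bromide
Conditions: PBr3 (0.4 equiv), Et2O, 0 °C, 1 h; used without chromatography
Reagents that add atoms: phosphorus tribromide, BrP(Br)Br
Why: Alcohol-to-bromide conversion through the bromophosphite (SN2 at a primary benzylic carbon), which is clean at 0 °C for this electron-rich benzyl alcohol and involves no stereocentre.

Step 2
Reactants: 3 dimethyl (4S,5S)-2,2-dimethyl-1,3-dioxolane-4,5-dicarboxylate (D-tartrate acetonide); 2 4-(benzyloxy)-3-methoxybenzyl bromide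
Product: 5 dimethyl (4S,5S)-4-[4-(benzyloxy)-3-methoxybenzyl]-2,2-dimethyl-1,3-dioxolane-4,5-dicarboxylate, via lithium enolate 4 (not isolated)
Conditions: LiN(i-Pr)2 (1.05 equiv), THF–DMPU 5:1, −78 °C, 30 min; then 2, −78 °C, 12 h
Reagents that add atoms: none
Why: Seebach-type alkylation of the tartrate acetonide enolate, in which the exocyclic lithium enolate keeps its β C–O bond in the nodal plane and so does not eliminate at −78 °C, and the benzylic bromide enters with retention (cis to the neighbouring ester), which sets C3 as a quaternary carbinol centre while the untouched centre stays S.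

Step 3
Reactants: 6 3,4-dihydroxy-5-methoxybenzaldehyde
Product: 7 3,4-bis(benzyloxy)-5-methoxybenzaldehyde
Conditions: BnBr (2.2 equiv), K2CO3 (2.5 equiv), DMF, 60 °C, 6 h
Reagents that add atoms: benzyl bromide, BrCc1ccccc1
Why: Williamson ether synthesis on both phenols gives a non-enolisable aldehyde that tolerates a lithium enolate, and no stereocentre is involved.

Step 4
Reactants: 5 dimethyl (4S,5S)-4-[4-(benzyloxy)-3-methoxybenzyl]-2,2-dimethyl-1,3-dioxolane-4,5-dicarboxylate; 7 3,4-bis(benzyloxy)-5-methoxybenzaldehyde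
Product: 10 methyl (3aS,6aS)-6-[3,4-bis(benzyloxy)-5-methoxyphenyl]-3a-[4-(benzyloxy)-3-methoxybenzyl]-2,2-dimethyl-4-oxotetrahydrofuro[3,4-d][1,3]dioxole-6a-carboxylate (C6 epimers), via lithium enolate 8 (not isolated), via lithium aldolate 9 (not isolated)
Conditions: LiN(i-Pr)2 (1.1 equiv), THF–DMPU 5:1, −78 °C, 1 h; 7, −78 °C to 0 °C, 3 h; aq NH4Cl
Reagents that add atoms: none
Why: Lithium enolate aldol addition followed by lactonisation, in which the second exocyclic enolate is attacked anti to the benzyl group and cis to the C3 ester (the sense seen in trans-dialkylated tartrates), which sets C2, and the alkoxide then closes a cis-fused γ-lactone onto the C3 ester, which blocks retro-aldol and differentiates the two carboxyl carbons, while the uncontrolled carbinol centre is erased in step 6.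

Step 5
Reactants: 10 methyl (3aS,6aS)-6-[3,4-bis(benzyloxy)-5-methoxyphenyl]-3a-[4-(benzyloxy)-3-methoxybenzyl]-2,2-dimethyl-4-oxotetrahydrofuro[3,4-d][1,3]dioxole-6a-carboxylate
Product: 12 methyl (4S,5R)-4-{[3,4-bis(benzyloxy)-5-methoxyphenyl](hydroxy)methyl}-5-[4-(benzyloxy)-3-methoxybenzyl]-5-(hydroxymethyl)-2,2-dimethyl-1,3-dioxolane-4-carboxylate (carbinol epimers), via lactol 11 (not isolated)
Conditions: i-Bu2AlH (1.2 equiv), CH2Cl2, −78 °C, 1 h; then MeOH, NaBH4 (2 equiv), −78 °C to 0 °C; aqueous work-up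
Reagents that add atoms: none
Why: Chemoselective lactone-to-lactol reduction followed by borohydride reduction of the ring-opened hydroxy aldehyde, which relies on the γ-lactone carbonyl being more Lewis basic and electrophilic than the neopentyl-type methyl ester, touches no stereocentre (C3 changes from S to R only through the priority change), and gives a stable product because the new CH2OH lies trans to the ester on the dioxolane and cannot lactonise yet.

Step 6
Reactants: 12 methyl (4S,5R)-4-{[3,4-bis(benzyloxy)-5-methoxyphenyl](hydroxy)methyl}-5-[4-(benzyloxy)-3-methoxybenzyl]-5-(hydroxymethyl)-2,2-dimethyl-1,3-dioxolane-4-carboxylate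
Product: 15 (3aR,9S,9aS)-7-(benzyloxy)-9-[3,4-bis(benzyloxy)-5-methoxyphenyl]-3a,9a-dihydroxy-6-methoxy-3a,4,9,9a-tetrahydronaphtho[2,3-c]furan-1(3H)-one, via tetraol ester 13 (not isolated), via hydroxy lactone 14 (not isolated)
Conditions: CF3CO2H–H2O 9:1, 0 °C, 1 h, then 35 °C, 8 h; aq NaHCO3 work-up
Reagents that add atoms: none
Why: Acid cascade of ketal hydrolysis, γ-lactonisation and intramolecular Friedel–Crafts alkylation, in which the ketal goes first because the C1 carbinol, flanked by the C2 oxygen and carbonyl, ionises far more slowly, the freed CH2OH then closes the butyrolactone, which holds the C2 carbonyl and C9 diequatorial and both OH groups axial, and ring A (para to OMe) finally adds to the benzylic cation through the half-chair with the pendant aryl pseudo-equatorial beside the small axial C2–OH, which sets C1 as S (aryl trans to the carbonyl, cis to C2–OH) from either carbinol epimer, in the same sense as the acid cyclisation of hydroxymatairesinol to α-conidendrin.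

Step 7
Reactants: 15 (3aR,9S,9aS)-7-(benzyloxy)-9-[3,4-bis(benzyloxy)-5-methoxyphenyl]-3a,9a-dihydroxy-6-methoxy-3a,4,9,9a-tetrahydronaphtho[2,3-c]furan-1(3H)-one
Product: 17 (1S,2S,3R)-7-(benzyloxy)-1-[3,4-bis(benzyloxy)-5-methoxyphenyl]-2,3-dihydroxy-3-(hydroxymethyl)-6-methoxy-1,2,3,4-tetrahydronaphthalene-2-carboxylic acid, via lithium carboxylate 16 (not isolated)
Conditions: LiOH (3 equiv), THF–H2O 3:1, 0 °C to rt, 2 h; 1 M HCl to pH 3 at 0 °C, extracted at once
Reagents that add atoms: lithium hydroxide, [Li+].[OH-]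
Why: Saponification (acyl–oxygen cleavage) of a strained trans-fused α-hydroxy γ-lactone is fast, breaks no bond at a stereocentre, and cold brief acidification avoids relactonisation.

Step 8
Reactants: 17 (1S,2S,3R)-7-(benzyloxy)-1-[3,4-bis(benzyloxy)-5-methoxyphenyl]-2,3-dihydroxy-3-(hydroxymethyl)-6-methoxy-1,2,3,4-tetrahydronaphthalene-2-carboxylic acid
Product: 18 plicatic acid, (1S,2S,3R)-1-(3,4-dihydroxy-5-methoxyphenyl)-2,3,7-trihydroxy-3-(hydroxymethyl)-6-methoxy-1,2,3,4-tetrahydronaphthalene-2-carboxylic acid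
Conditions: H2 (1 atm), Pd/C (10 wt %), MeOH, rt, 4 h; filtered under argon
Reagents that add atoms: none
Why: Catalytic hydrogenolysis of the three aryl benzyl ethers under neutral conditions spares the air- and base-sensitive catechol acid, and C1 carries no benzylic C–O bond, so no stereocentre is at risk.

## Compound list

1 | 4-(benzyloxy)-3-methoxybenzyl alcohol | COc1cc(CO)ccc1OCc1ccccc1 | starting material
2 | 4-(benzyloxy)-3-methoxybenzyl bromide | COc1cc(CBr)ccc1OCc1ccccc1 | intermediate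
3 | dimethyl (4S,5S)-2,2-dimethyl-1,3-dioxolane-4,5-dicarboxylate | COC(=O)[C@H]1OC(C)(C)O[C@@H]1C(=O)OC | starting material
4 | lithium enolate of 3 | COC(=O)[C@H]1OC(C)(C)OC1=C(OC)[O-].[Li+] | intermediate
5 | dimethyl (4S,5S)-4-[4-(benzyloxy)-3-methoxybenzyl]-2,2-dimethyl-1,3-dioxolane-4,5-dicarboxylate | COC(=O)[C@H]1OC(C)(C)O[C@]1(Cc2ccc(OCc3ccccc3)c(OC)c2)C(=O)OC | intermediate
6 | 3,4-dihydroxy-5-methoxybenzaldehyde | COc1cc(C=O)cc(O)c1O | starting material
7 | 3,4-bis(benzyloxy)-5-methoxybenzaldehyde | COc1cc(C=O)cc(OCc2ccccc2)c1OCc1ccccc1 | intermediate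
8 | lithium enolate of 5 | COC([O-])=C1OC(C)(C)O[C@]1(Cc2ccc(OCc3ccccc3)c(OC)c2)C(=O)OC.[Li+] | intermediate
9 | lithium aldolate from 8 and 7 (4S,5S; carbinol carbon undefined) | COC(=O)[C@@]1(C([O-])c2cc(OC)c(OCc3ccccc3)c(OCc3ccccc3)c2)OC(C)(C)O[C@]1(Cc2ccc(OCc3ccccc3)c(OC)c2)C(=O)OC.[Li+] | intermediate
10 | methyl (3aS,6aS)-6-[3,4-bis(benzyloxy)-5-methoxyphenyl]-3a-[4-(benzyloxy)-3-methoxybenzyl]-2,2-dimethyl-4-oxotetrahydrofuro[3,4-d][1,3]dioxole-6a-carboxylate (C6 epimers) | COC(=O)[C@@]12OC(C)(C)O[C@]1(Cc3ccc(OCc4ccccc4)c(OC)c3)C(=O)OC2c1cc(OC)c(OCc2ccccc2)c(OCc2ccccc2)c1 | intermediate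
11 | lactol of 10 (4-hydroxy in place of 4-oxo; C4 and C6 undefined) | COC(=O)[C@@]12OC(C)(C)O[C@]1(Cc3ccc(OCc4ccccc4)c(OC)c3)C(O)OC2c1cc(OC)c(OCc2ccccc2)c(OCc2ccccc2)c1 | intermediate
12 | methyl (4S,5R)-4-{[3,4-bis(benzyloxy)-5-methoxyphenyl](hydroxy)methyl}-5-[4-(benzyloxy)-3-methoxybenzyl]-5-(hydroxymethyl)-2,2-dimethyl-1,3-dioxolane-4-carboxylate (carbinol epimers) | COC(=O)[C@@]1(C(O)c2cc(OC)c(OCc3ccccc3)c(OCc3ccccc3)c2)OC(C)(C)O[C@@]1(CO)Cc1ccc(OCc2ccccc2)c(OC)c1 | intermediate
13 | methyl (2S,3R)-2-{[3,4-bis(benzyloxy)-5-methoxyphenyl](hydroxy)methyl}-3-[4-(benzyloxy)-3-methoxybenzyl]-2,3,4-trihydroxybutanoate (carbinol epimers) | COC(=O)[C@](O)(C(O)c1cc(OC)c(OCc2ccccc2)c(OCc2ccccc2)c1)[C@](O)(CO)Cc1ccc(OCc2ccccc2)c(OC)c1 | intermediate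
14 | (3S,4R)-3-{[3,4-bis(benzyloxy)-5-methoxyphenyl](hydroxy)methyl}-4-[4-(benzyloxy)-3-methoxybenzyl]-3,4-dihydroxydihydrofuran-2(3H)-one (carbinol epimers) | O=C1OC[C@](O)(Cc2ccc(OCc3ccccc3)c(OC)c2)[C@@]1(O)C(O)c1cc(OC)c(OCc2ccccc2)c(OCc2ccccc2)c1 | intermediate
15 | (3aR,9S,9aS)-7-(benzyloxy)-9-[3,4-bis(benzyloxy)-5-methoxyphenyl]-3a,9a-dihydroxy-6-methoxy-3a,4,9,9a-tetrahydronaphtho[2,3-c]furan-1(3H)-one | COc1cc2c(cc1OCc1ccccc1)[C@H](c1cc(OC)c(OCc3ccccc3)c(OCc3ccccc3)c1)[C@@]1(O)C(=O)OC[C@]1(O)C2 | intermediate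
16 | lithium salt of 17 | COc1cc2c(cc1OCc1ccccc1)[C@H](c1cc(OC)c(OCc3ccccc3)c(OCc3ccccc3)c1)[C@@](O)(C(=O)[O-])[C@](O)(CO)C2.[Li+] | intermediate
17 | (1S,2S,3R)-7-(benzyloxy)-1-[3,4-bis(benzyloxy)-5-methoxyphenyl]-2,3-dihydroxy-3-(hydroxymethyl)-6-methoxy-1,2,3,4-tetrahydronaphthalene-2-carboxylic acid | COc1cc2c(cc1OCc1ccccc1)[C@H](c1cc(OC)c(OCc3ccccc3)c(OCc3ccccc3)c1)[C@@](O)(C(=O)O)[C@](O)(CO)C2 | intermediate
18 | plicatic acid, (1S,2S,3R) | COc1cc2c(cc1O)[C@H](c1cc(O)c(O)c(OC)c1)[C@@](O)(C(=O)O)[C@](O)(CO)C2 | target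

## Step count and risk

Total step count: 8. Longest linear sequence: 7 (steps 1, 2, 4, 5, 6, 7, 8).

**Step 6 (acid cascade).**
- Risk: ring B may close while the ketal is still on. A trans-fused dioxolane would force both carboxyl-derived carbons axial and favour the C1 epimer. The C1 cation could also undergo a semipinacol shift from C2.
- Fallback: it sets out from 12 and removes the ability of C1 to ionise until the lactone is in place.
- MnO2 in CH2Cl2 oxidises only the benzylic carbinol to the aryl ketone methyl (4R,5R)-4-[3,4-bis(benzyloxy)-5-methoxybenzoyl]-5-[4-(benzyloxy)-3-methoxybenzyl]-5-(hydroxymethyl)-2,2-dimethyl-1,3-dioxolane-4-carboxylate F1.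
- 1 M HCl in THF at 40 °C hydrolyses the ketal to the keto triol ester F2, which lactonises in the flask to the keto lactone F3.
- NaBH4 and CeCl3 in MeOH at −78 °C reduce the ketone to give 14, now isolated.
- A separate Friedel–Crafts closure with CF3SO3H (5 mol %) in (CF3)2CHOH at 0 °C gives 15, where the route resumes.

**Step 5 (lactone reduced beside the methyl ester).**
- Risk: the hydride may also attack the ester, or the doubly flanked lactone may react too slowly.
- Fallback: it sets out from 10 and protects the C2 carboxyl as its carboxylate.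
- LiI in pyridine at reflux cleaves the methyl ester by SN2 attack at the methyl group and gives the lactone acid F4.
- LiBH4 (3 equiv) in THF leaves the lithium carboxylate alone and reduces the lactone to the dihydroxy acid F5.
- The aqueous CF3CO2H treatment of step 6 hydrolyses the ketal to the tetraol acid F6, which lactonises to 14 and cyclises to 15, where the route resumes.

**Step 4 (aldol of a hindered, thermally fragile enolate).**
- Risk: enolisation may be incomplete, or retro-aldol may outrun lactonisation.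
- Fallback: it sets out from 5 and replaces the reversible lithium aldol by an irreversible Lewis acid aldol.
- Enolate 8 is trapped in situ with Me3SiCl as the trimethylsilyl ketene acetal F7.
- Mukaiyama aldol addition of F7 to 7 (BF3·OEt2, CH2Cl2, −78 °C; open transition state, attack again anti to the benzyl group) gives the hydroxy diester F8.
- Catalytic DBU in CH2Cl2 at 0 °C closes the γ-lactone and gives 10, where the route resumes.

## Further compounds

F1 | step 6 | methyl (4R,5R)-4-[3,4-bis(benzyloxy)-5-methoxybenzoyl]-5-[4-(benzyloxy)-3-methoxybenzyl]-5-(hydroxymethyl)-2,2-dimethyl-1,3-dioxolane-4-carboxylate | COC(=O)[C@@]1(C(=O)c2cc(OC)c(OCc3ccccc3)c(OCc3ccccc3)c2)OC(C)(C)O[C@@]1(CO)Cc1ccc(OCc2ccccc2)c(OC)c1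
F2 | step 6 | methyl (2R,3R)-2-[3,4-bis(benzyloxy)-5-methoxybenzoyl]-3-[4-(benzyloxy)-3-methoxybenzyl]-2,3,4-trihydroxybutanoate | COC(=O)[C@](O)(C(=O)c1cc(OC)c(OCc2ccccc2)c(OCc2ccccc2)c1)[C@](O)(CO)Cc1ccc(OCc2ccccc2)c(OC)c1
F3 | step 6 | (3R,4R)-3-[3,4-bis(benzyloxy)-5-methoxybenzoyl]-4-[4-(benzyloxy)-3-methoxybenzyl]-3,4-dihydroxydihydrofuran-2(3H)-one | O=C1OC[C@](O)(Cc2ccc(OCc3ccccc3)c(OC)c2)[C@@]1(O)C(=O)c1cc(OC)c(OCc2ccccc2)c(OCc2ccccc2)c1
F4 | step 5 | (3aS,6aS)-6-[3,4-bis(benzyloxy)-5-methoxyphenyl]-3a-[4-(benzyloxy)-3-methoxybenzyl]-2,2-dimethyl-4-oxotetrahydrofuro[3,4-d][1,3]dioxole-6a-carboxylic acid (C6 epimers) | OC(=O)[C@@]12OC(C)(C)O[C@]1(Cc3ccc(OCc4ccccc4)c(OC)c3)C(=O)OC2c1cc(OC)c(OCc2ccccc2)c(OCc2ccccc2)c1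
F5 | step 5 | (4S,5R)-4-{[3,4-bis(benzyloxy)-5-methoxyphenyl](hydroxy)methyl}-5-[4-(benzyloxy)-3-methoxybenzyl]-5-(hydroxymethyl)-2,2-dimethyl-1,3-dioxolane-4-carboxylic acid (carbinol epimers) | OC(=O)[C@@]1(C(O)c2cc(OC)c(OCc3ccccc3)c(OCc3ccccc3)c2)OC(C)(C)O[C@@]1(CO)Cc1ccc(OCc2ccccc2)c(OC)c1
F6 | step 5 | (2S,3R)-2-{[3,4-bis(benzyloxy)-5-methoxyphenyl](hydroxy)methyl}-3-[4-(benzyloxy)-3-methoxybenzyl]-2,3,4-trihydroxybutanoic acid (carbinol epimers) | OC(=O)[C@](O)(C(O)c1cc(OC)c(OCc2ccccc2)c(OCc2ccccc2)c1)[C@](O)(CO)Cc1ccc(OCc2ccccc2)c(OC)c1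
F7 | step 4 | trimethylsilyl ketene acetal of 5 (alkene geometry undefined) | COC(O[Si](C)(C)C)=C1OC(C)(C)O[C@]1(Cc2ccc(OCc3ccccc3)c(OC)c2)C(=O)OC
F8 | step 4 | dimethyl (4S,5S)-4-{[3,4-bis(benzyloxy)-5-methoxyphenyl](hydroxy)methyl}-5-[4-(benzyloxy)-3-methoxybenzyl]-2,2-dimethyl-1,3-dioxolane-4,5-dicarboxylate (carbinol epimers) | COC(=O)[C@@]1(C(O)c2cc(OC)c(OCc3ccccc3)c(OCc3ccccc3)c2)OC(C)(C)O[C@]1(Cc2ccc(OCc3ccccc3)c(OC)c2)C(=O)OC
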